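**Plan**

- The target is achiral. Ring A is numbered as the benzoic acid (C1 CO2H, C2 OH, C4 OMe, C5 O-aryl, C6 pentyl) and ring B with primes (C1' CO2Me, C2' O-aryl, C4' OH, C6' 3-oxopentyl).
- Retrosynthesis first removes two benzyl groups from ring A and a dioxolane from the side-chain ketone, then cuts ring B at C3'–C4' and C5'–C6'.
- This cut is possible because the array C3'(H)–C2'(O-aryl)–C1'(CO2Me)–C6'(alkyl), with the C4' oxygen para to the ester, is C3–C4–C5–C6 of a 4-aryloxy-6-alkyl-2-pyrone-5-carboxylate plus the two carbons of a ketene acetal.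
- Further cuts: the diaryl ether at O–C2' (ring A phenol plus 4-tosyloxypyrone), the pyrone into dimethyl 3-oxopentanedioate and ketal-protected 4-oxohexanoic acid, and ring A back to olivetol.
- Forward: ring A comes from olivetol and is functionalized; the pyrone ring is built separately; the two are joined through oxygen; ring B is formed last by cycloaddition, loss of CO2 and aromatization; two deprotections finish.
- Stereochemistry: none to set; the bridgehead centres of the transient cycloadduct disappear on aromatization.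

Key step: step 12

Notation: ArA = 4-(benzyloxy)-3-(benzyloxycarbonyl)-6-methoxy-2-pentylphenyl (protected ring A, bonded through its C5 oxygen).
Assumption: ketene bis(trimethylsilyl) acetal is prepared in one step from trimethylsilyl acetate instead of being bought.

**Route**

Step 1
Reactants: 1 olivetol (5-pentylbenzene-1,3-diol)
Product: 2 olivetolic acid (2,4-dihydroxy-6-pentylbenzoic acid)
Conditions: MeOMgOCO2Me (2 M in DMF, 3 equiv), 120 °C, N2; then ice-cold 2 M HCl
Reagents that add atoms: methyl magnesium carbonate, COC(=O)O[Mg]OC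
Why: Kolbe–Schmitt-type carboxylation with Stiles' reagent, in which the magnesium phenoxide delivers CO2 to the ring carbon ortho to one hydroxyl and para to the other, and the chelated magnesium salicylate pulls the equilibrium to the acid.

Step 2
Reactants: 2 olivetolic acid
Product: 3 benzyl 2,4-dihydroxy-6-pentylbenzoate
Conditions: BnBr (1.05 equiv), KHCO3, DMF, rt
Reagents that add atoms: benzyl bromide, BrCc1ccccc1
Why: Bicarbonate deprotonates only the carboxylic acid, so SN2 O-alkylation of the carboxylate should give the benzyl ester and leave both phenols free.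

Step 3
Reactants: 3 benzyl 2,4-dihydroxy-6-pentylbenzoate
Product: 4 benzyl 2-hydroxy-4-methoxy-6-pentylbenzoate
Conditions: MeI (1.1 equiv), K2CO3, acetone, rt
Reagents that add atoms: iodomethane, CI
Why: Williamson etherification is expected at the unchelated, more acidic C4 hydroxyl, because the C2 hydroxyl is held in a hydrogen bond to the ester carbonyl and does not react at room temperature with one equivalent of MeI.

Step 4
Reactants: 4 benzyl 2-hydroxy-4-methoxy-6-pentylbenzoate
Product: 5 benzyl 2-(benzyloxy)-4-methoxy-6-pentylbenzoate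
Conditions: BnBr (1.5 equiv), K2CO3, DMF, 60 °C
Reagents that add atoms: benzyl bromide, BrCc1ccccc1
Why: Williamson etherification of the chelated phenol under more forcing conditions (polar aprotic solvent, heat, excess halide) should close the last free oxygen of ring A.

Step 5
Reactants: 5 benzyl 2-(benzyloxy)-4-methoxy-6-pentylbenzoate
Product: 6 benzyl 6-(benzyloxy)-3-bromo-4-methoxy-2-pentylbenzoate
Conditions: NBS (1.05 equiv), MeCN, 0 °C to rt, dark
Reagents that add atoms: N-bromosuccinimide, O=C1CCC(=O)N1Br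
Why: Electrophilic aromatic bromination should go to C5 of ring A (para to the benzyloxy group, ortho to the methoxy group), since the only other free position, C3, lies between two alkoxy groups and is the less reactive site of a 1,3-dialkoxyarene.

Step 6
Reactants: 6 benzyl 6-(benzyloxy)-3-bromo-4-methoxy-2-pentylbenzoate
Product: 8 benzyl 6-(benzyloxy)-3-hydroxy-4-methoxy-2-pentylbenzoate, via pinacol boronate 7 (not isolated)
Conditions: B2pin2, Pd(OAc)2 (5 mol %), SPhos (10 mol %), KOAc, 1,4-dioxane, 90 °C; then 30% H2O2, NaOH (aq), THF, 0 °C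
Reagents that add atoms: hydrogen peroxide, OO
Why: Miyaura borylation with an SPhos-ligated zerovalent palladium catalyst, which accepts di-ortho-substituted aryl bromides, followed by hydroperoxide oxidation of the C–B bond with 1,2-aryl shift, should give the phenol while the hindered benzyl ester stays intact at 0 °C.

Step 7
Reactants: 9 4-oxohexanoic acid
Product: 11 3-(2-ethyl-1,3-dioxolan-2-yl)propanoic acid, via hydroxyethyl ester ketal 10 (not isolated)
Conditions: HOCH2CH2OH (3 equiv), TsOH·H2O (cat.), toluene, reflux, Dean–Stark; then NaOH, MeOH/H2O, rt; NaH2PO4 (aq) to pH 5, 0 °C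
Reagents that add atoms: ethylene glycol, OCCO
Why: Acid-catalysed ketalization with azeotropic removal of water also esterifies the acid with glycol, and saponification converges on the ketal acid, since the dioxolane is stable to base and to brief contact with a pH 5 buffer.

Step 8
Reactants: 11 3-(2-ethyl-1,3-dioxolan-2-yl)propanoic acid; 12 dimethyl 3-oxopentanedioate
Product: 15 methyl 6-[2-(2-ethyl-1,3-dioxolan-2-yl)ethyl]-4-hydroxy-2-oxo-2H-pyran-5-carboxylate, via acid chloride 13 (not isolated), via acylated keto diester 14 (not isolated)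
Conditions: 11, 1-chloro-N,N,2-trimethylprop-1-en-1-amine, CH2Cl2, 0 °C to rt; then 12 (1.5 equiv), MgCl2, pyridine, CH2Cl2, 0 °C to rt; then DBU, toluene, 80 °C; NaH2PO4 (aq) work-up
Reagents that add atoms: none
Why: The Ghosez reagent forms the acid chloride without releasing HCl, the magnesium chelate of the keto diester is C-acylated (Rathke-type acylation of a beta-keto ester), and the enol oxygen of the new acyl group lactonizes onto the remote ester, the only six-membered closure available, to give the 4-hydroxy-2-pyrone.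

Step 9
Reactants: 15 methyl 6-[2-(2-ethyl-1,3-dioxolan-2-yl)ethyl]-4-hydroxy-2-oxo-2H-pyran-5-carboxylate
Product: 16 methyl 6-[2-(2-ethyl-1,3-dioxolan-2-yl)ethyl]-2-oxo-4-(tosyloxy)-2H-pyran-5-carboxylate
Conditions: TsCl, Et3N, CH2Cl2, 0 °C
Reagents that add atoms: p-toluenesulfonyl chloride, Cc1ccc(cc1)S(Cl)(=O)=O
Why: O-Sulfonylation of the vinylogous acid at its C4 oxygen is the standard entry to 4-tosyloxy-2-pyrones and runs under basic conditions that do not touch the dioxolane.

Step 10
Reactants: 16 methyl 6-[2-(2-ethyl-1,3-dioxolan-2-yl)ethyl]-2-oxo-4-(tosyloxy)-2H-pyran-5-carboxylate; 8 benzyl 6-(benzyloxy)-3-hydroxy-4-methoxy-2-pentylbenzoate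
Product: 17 methyl 4-(ArA-oxy)-6-[2-(2-ethyl-1,3-dioxolan-2-yl)ethyl]-2-oxo-2H-pyran-5-carboxylate
Conditions: Cs2CO3, MeCN, rt to 40 °C
Reagents that add atoms: none
Why: Addition–elimination (vinylogous acyl substitution) of the cesium phenoxide at pyrone C4, which is beta to the lactone carbonyl and carries the sulfonate leaving group, should form the aryl ether, the poorly solvated cesium phenoxide compensating for the two ortho substituents of ring A.

Step 11
Reactants: 18 trimethylsilyl acetate
Product: 19 ketene bis(trimethylsilyl) acetal (1,1-bis(trimethylsilyloxy)ethene)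
Conditions: LiN(iPr)2, THF, −78 °C; TMSCl, −78 °C to rt; distillation
Reagents that add atoms: chlorotrimethylsilane, C[Si](C)(C)Cl
Why: Kinetic enolization of the silyl ester and O-silylation of the lithium enolate is the established preparation of bis-silyl ketene acetals, and distillation removes the C-silylated by-product.

Step 12
Reactants: 17 methyl 4-(ArA-oxy)-6-[2-(2-ethyl-1,3-dioxolan-2-yl)ethyl]-2-oxo-2H-pyran-5-carboxylate; 19 ketene bis(trimethylsilyl) acetal
Product: 23 methyl 2-(ArA-oxy)-6-[2-(2-ethyl-1,3-dioxolan-2-yl)ethyl]-4-hydroxybenzoate, via bridged lactone 20 (not isolated), via cyclohexadiene 21 (not isolated), via aryl silyl ether 22 (not isolated)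
Conditions: 19 (5 equiv), toluene, 110 °C, sealed tube; then MeOH, K2CO3 (cat.), rt
Reagents that add atoms: none
Why: The electron-poor pyrone 17 and the electron-rich ketene acetal 19 should combine in a concerted but strongly asynchronous inverse-electron-demand Diels–Alder reaction, the CH2 terminus of 19 bonding to pyrone C6 (the C5'–C6' bond) and the acetal carbon to pyrone C3 (the C3'–C4' bond) to give bridged lactone 20; retro-[4+2] loss of CO2 gives cyclohexadiene 21, 1,2-elimination of trimethylsilanol aromatizes it to 22, and methanolysis frees the C4' phenol. The closest known reaction type is the cycloaddition of 2-pyrone-5-carboxylates (coumalates, isodehydroacetates) with ketene acetals, which gives para-oxygenated benzoates after loss of CO2 and an alcohol. Ring B is closed as a six-membered carbocycle by an intermolecular [4+2] cycloaddition that makes both new ring bonds, not by cyclization of a chain. No stereocentre remains, because the two bridgehead centres of racemic 20 are destroyed when CO2 leaves. The step needs regioselectivity (CH2 to C6, not to C3 or C4) and chemoselectivity over displacement of the C4 aryloxy group; C6 is beta to the C5 ester and the terminus of the dienyl lactone and so carries the largest LUMO coefficient, whereas C4 is a vinylogous carbonate carbon damped by the aryloxy lone pair and shielded by the di-ortho-substituted ring A. Heating in toluene without Lewis acid or fluoride keeps 19 a neutral pi-nucleophile, so an ionic addition–elimination at C4 has no easy path.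

Step 13
Reactants: 23 methyl 2-(ArA-oxy)-6-[2-(2-ethyl-1,3-dioxolan-2-yl)ethyl]-4-hydroxybenzoate
Product: 24 methyl 2-(ArA-oxy)-4-hydroxy-6-(3-oxopentyl)benzoate
Conditions: 1 M HCl (aq), THF, rt
Reagents that add atoms: water, O
Why: Acid-catalysed hydrolysis of the dioxolane should free the ketone, while the two hindered benzoate esters, the benzyl ether and the diaryl ether are stable to dilute acid at room temperature.

Step 14
Reactants: 24 methyl 2-(ArA-oxy)-4-hydroxy-6-(3-oxopentyl)benzoate
Product: 25 epiphorellic acid 2 (6-hydroxy-3-[5-hydroxy-2-(methoxycarbonyl)-3-(3-oxopentyl)phenoxy]-4-methoxy-2-pentylbenzoic acid)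
Conditions: H2 (1 atm), 10% Pd/C, EtOAc, rt
Reagents that add atoms: none
Why: Catalytic hydrogenolysis cleaves the benzyl ester and the benzyl ether under neutral conditions at room temperature, which spares the dialkyl ketone, the methyl ester and the diaryl ether and avoids acid- or heat-induced decarboxylation of the salicylic acid.

**Compound list**

1 | olivetol (5-pentylbenzene-1,3-diol) | CCCCCc1cc(O)cc(O)c1 | starting material
2 | olivetolic acid (2,4-dihydroxy-6-pentylbenzoic acid) | CCCCCc1cc(O)cc(O)c1C(=O)O | intermediate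
3 | benzyl 2,4-dihydroxy-6-pentylbenzoate | CCCCCc1cc(O)cc(O)c1C(=O)OCc1ccccc1 | intermediate
4 | benzyl 2-hydroxy-4-methoxy-6-pentylbenzoate | CCCCCc1cc(OC)cc(O)c1C(=O)OCc1ccccc1 | intermediate
5 | benzyl 2-(benzyloxy)-4-methoxy-6-pentylbenzoate | CCCCCc1cc(OC)cc(OCc2ccccc2)c1C(=O)OCc1ccccc1 | intermediate
6 | benzyl 6-(benzyloxy)-3-bromo-4-methoxy-2-pentylbenzoate | CCCCCc1c(Br)c(OC)cc(OCc2ccccc2)c1C(=O)OCc1ccccc1 | intermediate
7 | benzyl 6-(benzyloxy)-4-methoxy-2-pentyl-3-(4,4,5,5-tetramethyl-1,3,2-dioxaborolan-2-yl)benzoate | CCCCCc1c(B2OC(C)(C)C(C)(C)O2)c(OC)cc(OCc2ccccc2)c1C(=O)OCc1ccccc1 | intermediate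
8 | benzyl 6-(benzyloxy)-3-hydroxy-4-methoxy-2-pentylbenzoate (ring A phenol) | CCCCCc1c(O)c(OC)cc(OCc2ccccc2)c1C(=O)OCc1ccccc1 | intermediate
9 | 4-oxohexanoic acid | CCC(=O)CCC(=O)O | starting material
10 | 2-hydroxyethyl 3-(2-ethyl-1,3-dioxolan-2-yl)propanoate | CCC1(CCC(=O)OCCO)OCCO1 | intermediate
11 | 3-(2-ethyl-1,3-dioxolan-2-yl)propanoic acid | CCC1(CCC(=O)O)OCCO1 | intermediate
12 | dimethyl 3-oxopentanedioate | COC(=O)CC(=O)CC(=O)OC | starting material
13 | 3-(2-ethyl-1,3-dioxolan-2-yl)propanoyl chloride | CCC1(CCC(=O)Cl)OCCO1 | intermediate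
14 | dimethyl 2-[3-(2-ethyl-1,3-dioxolan-2-yl)propanoyl]-3-oxopentanedioate | COC(=O)CC(=O)C(C(=O)OC)C(=O)CCC1(CC)OCCO1 | intermediate
15 | methyl 6-[2-(2-ethyl-1,3-dioxolan-2-yl)ethyl]-4-hydroxy-2-oxo-2H-pyran-5-carboxylate | O=C1C=C(O)C(C(=O)OC)=C(CCC2(CC)OCCO2)O1 | intermediate
16 | methyl 6-[2-(2-ethyl-1,3-dioxolan-2-yl)ethyl]-2-oxo-4-(tosyloxy)-2H-pyran-5-carboxylate | O=C1C=C(OS(=O)(=O)c2ccc(C)cc2)C(C(=O)OC)=C(CCC2(CC)OCCO2)O1 | intermediate
17 | methyl 4-[4-(benzyloxy)-3-(benzyloxycarbonyl)-6-methoxy-2-pentylphenoxy]-6-[2-(2-ethyl-1,3-dioxolan-2-yl)ethyl]-2-oxo-2H-pyran-5-carboxylate | O=C1C=C(Oc2c(CCCCC)c(C(=O)OCc3ccccc3)c(OCc3ccccc3)cc2OC)C(C(=O)OC)=C(CCC2(CC)OCCO2)O1 | intermediate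
18 | trimethylsilyl acetate | CC(=O)O[Si](C)(C)C | starting material
19 | ketene bis(trimethylsilyl) acetal (1,1-bis(trimethylsilyloxy)ethene) | C=C(O[Si](C)(C)C)O[Si](C)(C)C | intermediate
20 | racemic bridged lactone: methyl 5-(ArA-oxy)-1-[2-(2-ethyl-1,3-dioxolan-2-yl)ethyl]-3-oxo-8,8-bis(trimethylsilyloxy)-2-oxabicyclo[2.2.2]oct-5-ene-6-carboxylate | O=C1OC2(CCC3(CC)OCCO3)CC(O[Si](C)(C)C)(O[Si](C)(C)C)C1C(Oc4c(CCCCC)c(C(=O)OCc5ccccc5)c(OCc5ccccc5)cc4OC)=C2C(=O)OC | intermediate
21 | methyl 6-(ArA-oxy)-2-[2-(2-ethyl-1,3-dioxolan-2-yl)ethyl]-4,4-bis(trimethylsilyloxy)cyclohexa-1,5-diene-1-carboxylate | COC(=O)C1=C(CCC2(CC)OCCO2)CC(O[Si](C)(C)C)(O[Si](C)(C)C)C=C1Oc1c(CCCCC)c(C(=O)OCc2ccccc2)c(OCc2ccccc2)cc1OC | intermediate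
22 | methyl 2-(ArA-oxy)-6-[2-(2-ethyl-1,3-dioxolan-2-yl)ethyl]-4-(trimethylsilyloxy)benzoate | COC(=O)c1c(Oc2c(CCCCC)c(C(=O)OCc3ccccc3)c(OCc3ccccc3)cc2OC)cc(O[Si](C)(C)C)cc1CCC1(CC)OCCO1 | intermediate
23 | methyl 2-[4-(benzyloxy)-3-(benzyloxycarbonyl)-6-methoxy-2-pentylphenoxy]-6-[2-(2-ethyl-1,3-dioxolan-2-yl)ethyl]-4-hydroxybenzoate | COC(=O)c1c(Oc2c(CCCCC)c(C(=O)OCc3ccccc3)c(OCc3ccccc3)cc2OC)cc(O)cc1CCC1(CC)OCCO1 | intermediate
24 | methyl 2-[4-(benzyloxy)-3-(benzyloxycarbonyl)-6-methoxy-2-pentylphenoxy]-4-hydroxy-6-(3-oxopentyl)benzoate | COC(=O)c1c(Oc2c(CCCCC)c(C(=O)OCc3ccccc3)c(OCc3ccccc3)cc2OC)cc(O)cc1CCC(=O)CC | intermediate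
25 | epiphorellic acid 2 (6-hydroxy-3-[5-hydroxy-2-(methoxycarbonyl)-3-(3-oxopentyl)phenoxy]-4-methoxy-2-pentylbenzoic acid) | CCCCCc1c(Oc2cc(O)cc(CCC(=O)CC)c2C(=O)OC)c(OC)cc(O)c1C(=O)O | target

**Count and risks**

Total step count: 14. Longest linear sequence: 10 steps (steps 1–6, 10, 12, 13, 14). The pyrone branch (steps 7–9) and the ketene acetal (step 11) are convergent side branches.

Steps most likely to fail:

1. Step 12. The cycloaddition may be too slow, because the C4 aryloxy donor and the fully substituted C6 lower the reactivity of the diene. Thermal O-to-C silyl migration of the ketene acetal, or silyl transfer and substitution at C4, could then consume the reagents first. The fallback sets out from 17 and rejoins the route at 25; it uses a ketene dialkyl acetal, the thermally robust and best-documented dienophile class for pyrone carboxylates.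
   - Commercial bromoacetaldehyde diethyl acetal is transacetalized with benzyl alcohol (TsOH cat., ethanol distilled off) to 2-bromo-1,1-bis(benzyloxy)ethane F1.
   - KOtBu in THF eliminates HBr to give 1,1-bis(benzyloxy)ethene F2.
   - Heating 17 with F2 in toluene or xylene (110–140 °C) should give, after loss of CO2 and benzyl alcohol, methyl 4-(benzyloxy)-2-(ArA-oxy)-6-[2-(2-ethyl-1,3-dioxolan-2-yl)ethyl]benzoate F3.
   - 1 M HCl in THF would convert it into methyl 4-(benzyloxy)-2-(ArA-oxy)-6-(3-oxopentyl)benzoate F4.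
   - Hydrogenolysis over Pd/C would then remove all three benzyl groups at once to give 25.

2. Step 10. The phenoxide may attack sulfur instead of C4 (sulfonyl transfer, returning 15 and tosylating the phenol), or the di-ortho-substituted phenoxide may add too slowly, so that ring opening at C2 or C6 competes. The fallback sets out from 15 and rejoins the route at 17; it replaces the sulfonate by a halide, for which attack at the leaving group is not possible.
   - Neutral Appel-type deoxychlorination of the vinylogous acid (PPh3, CCl4, MeCN, rt) should give methyl 4-chloro-6-[2-(2-ethyl-1,3-dioxolan-2-yl)ethyl]-2-oxo-2H-pyran-5-carboxylate F5 without endangering the dioxolane.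
   - F5 with phenol 8 and K2CO3 in DMF, the known way from 4-halo-2-pyrones to 4-aryloxy-2-pyrones, should give 17.

3. Step 8. The gamma-ketal acyl chloride may decompose, the dioxolane may be lost to adventitious HCl, or O-acylation and double acylation of the keto diester may compete. The fallback sets out from 11 and rejoins the route at 14; it uses a chloride-free acyl donor.
   - N,N'-Carbonyldiimidazole in THF converts 11 into 1-[3-(2-ethyl-1,3-dioxolan-2-yl)propanoyl]-1H-imidazole F6.
   - F6 is C-acylated by the magnesium enolate of 12 (MgCl2, Et3N, MeCN, rt; Masamune-type acylation) to give 14.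
   - 14 is cyclized with DBU as in step 8.

**Further compounds**

F1 | step 12 | 2-bromo-1,1-bis(benzyloxy)ethane | BrCC(OCc1ccccc1)OCc1ccccc1
F2 | step 12 | 1,1-bis(benzyloxy)ethene | C=C(OCc1ccccc1)OCc1ccccc1
F3 | step 12 | methyl 4-(benzyloxy)-2-[4-(benzyloxy)-3-(benzyloxycarbonyl)-6-methoxy-2-pentylphenoxy]-6-[2-(2-ethyl-1,3-dioxolan-2-yl)ethyl]benzoate | COC(=O)c1c(Oc2c(CCCCC)c(C(=O)OCc3ccccc3)c(OCc3ccccc3)cc2OC)cc(OCc2ccccc2)cc1CCC1(CC)OCCO1
F4 | step 12 | methyl 4-(benzyloxy)-2-[4-(benzyloxy)-3-(benzyloxycarbonyl)-6-methoxy-2-pentylphenoxy]-6-(3-oxopentyl)benzoate | COC(=O)c1c(Oc2c(CCCCC)c(C(=O)OCc3ccccc3)c(OCc3ccccc3)cc2OC)cc(OCc2ccccc2)cc1CCC(=O)CC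
F5 | step 10 | methyl 4-chloro-6-[2-(2-ethyl-1,3-dioxolan-2-yl)ethyl]-2-oxo-2H-pyran-5-carboxylate | O=C1C=C(Cl)C(C(=O)OC)=C(CCC2(CC)OCCO2)O1
F6 | step 8 | 1-[3-(2-ethyl-1,3-dioxolan-2-yl)propanoyl]-1H-imidazole | CCC1(CCC(=O)n2ccnc2)OCCO1
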